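**Retrosynthetic overview**
- Target ⇐ its 7,4'-bis-MOM ether (acid deprotection last).
- Ring C, the only ring built, ⇐ 2'-hydroxychalcone: oxa-Michael closure (chalcone-isomerase-like) merged with C3 hydroxylation (flavanone-3-hydroxylase-like) in one asymmetric oxidative cascade that sets C2 and C3 together.
- Chalcone ⇐ Claisen–Schmidt union of unprotected 3,5-diprenylresacetophenone and 3-prenyl-4-hydroxybenzaldehyde, then selective bis-MOM capping.
- Both fragments ⇐ direct C-prenylation of 2,4-dihydroxyacetophenone and 4-hydroxybenzaldehyde with prenyl bromide.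
- Ring order: rings A and B are bought as aromatics; ring C is closed in the penultimate step.

Abbreviations: prenyl = 3-methylbut-2-en-1-yl; MOM = methoxymethyl.
Assumption: the absolute sense of induction in step 5 cannot be predicted for a new reaction; the cinchonidine-derived catalyst is written, and its commercial cinchonine pseudoenantiomer replaces it if the first run (CD and optical rotation against the natural product) shows the (2S,3S) series.

**Step 1**
Reactants: 1 2,4-dihydroxyacetophenone; 2 prenyl bromide (1-bromo-3-methylbut-2-ene)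
Product: 3 1-[2,4-dihydroxy-3,5-bis(3-methylbut-2-en-1-yl)phenyl]ethan-1-one
Conditions: 2 (2.3 equiv), 10% aq KOH, 0 °C → rt, 18 h; chromatography
Reagents that add atoms: prenyl bromide (2), CC(C)=CCBr
Why: C-alkylation of the ambident resorcinol dianion in water (Friedel–Crafts-type phenoxide C-prenylation) can only occur at C3 and C5, so excess bromide converges on the 3,5-diprenyl compound (modest yield, separated from mono- and O-prenyl by-products); no stereocentre.

**Step 2**
Reactants: 4 4-hydroxybenzaldehyde; 2 prenyl bromide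
Product: 5 4-hydroxy-3-(3-methylbut-2-en-1-yl)benzaldehyde
Conditions: 2 (1.1 equiv), 10% aq KOH, rt, 16 h; chromatography
Reagents that add atoms: prenyl bromide (2), CC(C)=CCBr
Why: aqueous phenoxide C-prenylation goes ortho to the oxide because the para position carries the formyl group; the O-prenyl ether is the separable by-product; no stereocentre.

**Step 3**
Reactants: 3 1-[2,4-dihydroxy-3,5-bis(3-methylbut-2-en-1-yl)phenyl]ethan-1-one; 5 4-hydroxy-3-(3-methylbut-2-en-1-yl)benzaldehyde
Product: 6 (E)-1-[2,4-dihydroxy-3,5-bis(3-methylbut-2-en-1-yl)phenyl]-3-[4-hydroxy-3-(3-methylbut-2-en-1-yl)phenyl]prop-2-en-1-one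
Conditions: 60% aq KOH (15 equiv), EtOH, rt, 72 h, Ar; then cold dilute HCl to pH 5
Reagents that add atoms: none
Why: Claisen–Schmidt aldol condensation of the per-phenoxide partners (slow but known for polyhydroxychalcones) ends in E1cB dehydration to the conjugated E-enone, and the prenyl groups are inert to base.

**Step 4**
Reactants: 6 the trihydroxy-triprenylchalcone; 7 chloromethyl methyl ether (MOMCl)
Product: 8 (E)-1-[2-hydroxy-4-(methoxymethoxy)-3,5-bis(3-methylbut-2-en-1-yl)phenyl]-3-[4-(methoxymethoxy)-3-(3-methylbut-2-en-1-yl)phenyl]prop-2-en-1-one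
Conditions: MOMCl (2.4 equiv), K2CO3 (4 equiv), acetone, 0 °C → rt
Reagents that add atoms: MOMCl (7), COCCl
Why: Williamson-type O-alkylation caps only the 4- and 4'-phenols because the 2'-OH is locked in a hydrogen bond to the carbonyl; the caps stop para-phenoxide formation, which would deactivate the enone in step 5.

**Step 5**
Reactants: 8 the 2'-hydroxy-bis-MOM chalcone; 9 hydrogen peroxide
Product: 11 (2R,3R)-3-hydroxy-7-(methoxymethoxy)-2-[4-(methoxymethoxy)-3-(3-methylbut-2-en-1-yl)phenyl]-6,8-bis(3-methylbut-2-en-1-yl)-2,3-dihydro-4H-chromen-4-one, via (2S)-flavanone enolate 10 (not isolated)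
Conditions: 30% aq H2O2 (3 equiv), LiOH·H2O (1.5 equiv), N-(9-anthracenylmethyl)cinchonidinium chloride (10 mol %), toluene/H2O, 0 °C, stopped just short of full conversion; then aq Na2S2O3/NH4Cl
Reagents that add atoms: hydrogen peroxide (9), OO
Why: Proposed new method: under phase transfer the 2'-phenoxide, ion-paired with the chiral ammonium, closes by reversible 6-endo oxa-Michael addition to enolate 10, whose enantiomers interconvert by ring opening, and the (2S)-enolate ion pair is hydroxylated faster at C3 by neutral H2O2 (enolate carbon attacks the O–O bond) anti to the C2 aryl group, so one dynamic kinetic event sets C2 (R in the product), C3 (R) and the 2,3-trans relation, which is also the thermodynamic one; the closest known reactions are the Algar–Flynn–Oyamada oxidation (racemic trans-dihydroflavonols from 6'-unsubstituted 2'-hydroxychalcones) and cinchona phase-transfer α-hydroxylation of ketone enolates and epoxidation of chalcones with peroxides, and alkaline H2O2 leaves prenyl alkenes and MOM ethers untouched.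

**Step 6**
Reactants: 11 the (2R,3R)-bis-MOM dihydroflavonol
Product: 12 lespeflorin B3, (2R,3R)-3,7-dihydroxy-2-[4-hydroxy-3-(3-methylbut-2-en-1-yl)phenyl]-6,8-bis(3-methylbut-2-en-1-yl)-2,3-dihydro-4H-chromen-4-one
Conditions: 3 M aq HCl, MeOH, 40 °C, 2 h (monitored)
Reagents that add atoms: none
Why: acid-catalysed acetal cleavage (transacetalisation to dimethoxymethane) frees both phenols under conditions known to spare prenyl groups ortho to phenols when kept brief, and without base there is no enolisation or ring opening, so C2 and C3 are untouched.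

**Compound list**
1 | 2,4-dihydroxyacetophenone | CC(=O)c1ccc(O)cc1O | starting material
2 | prenyl bromide (1-bromo-3-methylbut-2-ene) | CC(C)=CCBr | starting material
3 | 1-[2,4-dihydroxy-3,5-bis(3-methylbut-2-en-1-yl)phenyl]ethan-1-one | CC(=O)c1cc(CC=C(C)C)c(O)c(CC=C(C)C)c1O | intermediate
4 | 4-hydroxybenzaldehyde | O=Cc1ccc(O)cc1 | starting material
5 | 4-hydroxy-3-(3-methylbut-2-en-1-yl)benzaldehyde | CC(C)=CCc1cc(C=O)ccc1O | intermediate
6 | (E)-1-[2,4-dihydroxy-3,5-bis(3-methylbut-2-en-1-yl)phenyl]-3-[4-hydroxy-3-(3-methylbut-2-en-1-yl)phenyl]prop-2-en-1-one | CC(C)=CCc1cc(/C=C/C(=O)c2cc(CC=C(C)C)c(O)c(CC=C(C)C)c2O)ccc1O | intermediate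
7 | chloromethyl methyl ether (MOMCl) | COCCl | starting material
8 | (E)-1-[2-hydroxy-4-(methoxymethoxy)-3,5-bis(3-methylbut-2-en-1-yl)phenyl]-3-[4-(methoxymethoxy)-3-(3-methylbut-2-en-1-yl)phenyl]prop-2-en-1-one | CC(C)=CCc1cc(/C=C/C(=O)c2cc(CC=C(C)C)c(OCOC)c(CC=C(C)C)c2O)ccc1OCOC | intermediate
9 | hydrogen peroxide | OO | starting material
10 | (2S)-7-(methoxymethoxy)-2-[4-(methoxymethoxy)-3-prenylphenyl]-6,8-diprenyl-2H-chromen-4-olate (flavanone enolate, ammonium ion pair) | CC(C)=CCc1cc([C@H]2Oc3c(cc(CC=C(C)C)c(OCOC)c3CC=C(C)C)C([O-])=C2)ccc1OCOC | intermediate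
11 | (2R,3R)-3-hydroxy-7-(methoxymethoxy)-2-[4-(methoxymethoxy)-3-(3-methylbut-2-en-1-yl)phenyl]-6,8-bis(3-methylbut-2-en-1-yl)-2,3-dihydro-4H-chromen-4-one | CC(C)=CCc1cc([C@H]2Oc3c(cc(CC=C(C)C)c(OCOC)c3CC=C(C)C)C(=O)[C@@H]2O)ccc1OCOC | intermediate
12 | lespeflorin B3, (2R,3R)-3,7-dihydroxy-2-[4-hydroxy-3-(3-methylbut-2-en-1-yl)phenyl]-6,8-bis(3-methylbut-2-en-1-yl)-2,3-dihydro-4H-chromen-4-one | CC(C)=CCc1cc([C@H]2Oc3c(cc(CC=C(C)C)c(O)c3CC=C(C)C)C(=O)[C@@H]2O)ccc1O | target

**Totals**
Total steps: 6. Longest linear sequence: 5 (steps 1, 3, 4, 5, 6).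

**Three steps most likely to fail**

Step 5 is the main risk. The cascade is new, so the enantiomeric excess and its sense are unproven. Over-oxidation to the flavonol, aurone formation and base-induced ring opening of the product also threaten it. If the ee of 11 is incomplete, it is raised by recrystallisation or chiral chromatography before step 6. The fallback sets out from 8 and comes back at 12. The chelated 2'-OH is capped (NaH, MOMCl, DMF, 0 °C) to give (E)-1-[2,4-bis(methoxymethoxy)-3,5-bis(3-methylbut-2-en-1-yl)phenyl]-3-[4-(methoxymethoxy)-3-(3-methylbut-2-en-1-yl)phenyl]prop-2-en-1-one F1. Juliá–Colonna epoxidation (poly-L-leucine, urea–H2O2, DBU, THF, rt), whose sense for chalcones is reliable, gives [(2R,3S)-3-[4-(methoxymethoxy)-3-(3-methylbut-2-en-1-yl)phenyl]oxiran-2-yl][2,4-bis(methoxymethoxy)-3,5-bis(3-methylbut-2-en-1-yl)phenyl]methanone F2. Treatment with 3 M HCl in MeOH at 45 °C then removes all three MOM groups, and the freed 2'-phenol opens the oxirane at the benzylic carbon with inversion (6-endo). C3 keeps the epoxide Cα configuration, so 12 forms directly; any cis epimer from SN1 leakage is removed by chromatography.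

Step 3 is the second risk. Both partners are deactivated as para-phenoxides, so the unprotected condensation may stall or give a low yield. The fallback sets out from 3 and 5 and comes back at 8. Each fragment is MOM-protected first (MOMCl, K2CO3, acetone, rt; the chelated OH of 3 is untouched), giving 1-[2-hydroxy-4-(methoxymethoxy)-3,5-bis(3-methylbut-2-en-1-yl)phenyl]ethan-1-one F3 and 4-(methoxymethoxy)-3-(3-methylbut-2-en-1-yl)benzaldehyde F4. Their Claisen–Schmidt condensation (KOH, EtOH/H2O, rt) is then a normal, high-yielding one and gives 8 directly. Steps 3 and 4 are replaced at the cost of one extra step.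

Step 1 is the third risk. Double C-prenylation gives mixtures of mono-, di-, geminal and O-prenyl products, and the yield of 3 may be too low to supply the route. The fallback sets out from 1 and comes back at 3. Iodination (I2, HIO3, EtOH/H2O, 40 °C) fixes both positions as 1-(2,4-dihydroxy-3,5-diiodophenyl)ethan-1-one F5. A double Stille coupling with tributyl(3-methylbut-2-en-1-yl)stannane (Pd(PPh3)4, DMF, 90 °C) then places the linear prenyl groups by ipso substitution to give 3.

**Further compounds**
F1 | step 5 | (E)-1-[2,4-bis(methoxymethoxy)-3,5-bis(3-methylbut-2-en-1-yl)phenyl]-3-[4-(methoxymethoxy)-3-(3-methylbut-2-en-1-yl)phenyl]prop-2-en-1-one | CC(C)=CCc1cc(/C=C/C(=O)c2cc(CC=C(C)C)c(OCOC)c(CC=C(C)C)c2OCOC)ccc1OCOC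
F2 | step 5 | [(2R,3S)-3-[4-(methoxymethoxy)-3-(3-methylbut-2-en-1-yl)phenyl]oxiran-2-yl][2,4-bis(methoxymethoxy)-3,5-bis(3-methylbut-2-en-1-yl)phenyl]methanone | O=C(c1cc(CC=C(C)C)c(OCOC)c(CC=C(C)C)c1OCOC)[C@@H]2O[C@H]2c3ccc(OCOC)c(CC=C(C)C)c3
F3 | step 3 | 1-[2-hydroxy-4-(methoxymethoxy)-3,5-bis(3-methylbut-2-en-1-yl)phenyl]ethan-1-one | CC(=O)c1cc(CC=C(C)C)c(OCOC)c(CC=C(C)C)c1O
F4 | step 3 | 4-(methoxymethoxy)-3-(3-methylbut-2-en-1-yl)benzaldehyde | CC(C)=CCc1cc(C=O)ccc1OCOC
F5 | step 1 | 1-(2,4-dihydroxy-3,5-diiodophenyl)ethan-1-one | CC(=O)c1cc(I)c(O)c(I)c1O
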